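**Plan**

1. Ring numbering follows the target name: C1 ester carbinol, C2 CH2, C3(Me)=C4, C5, C6, C7(Me)=C8, C9 carbinol, C10 isopropyl-bearing carbon. The retrosynthesis cuts, in order, the ester C–O at O1, the ring bond C2–C3, the C1–B and C2–B bonds (back to a vinyl group), C9–C10, and the C3=C4 alkene; C4–C9 come from neryl acetate.
2. Enabling feature: in the cyclodeca-3,7-diene ring, C2 is a lone sp3 CH2 between the C1 carbinol and the methyl-bearing sp2 C3. C1–C2 is therefore the retron of a vinyl group that can carry two boron atoms: the one on C2 closes the ring onto a (Z)-alkenyl iodide, and the one on C1 is the masked ester oxygen, which never has to be told apart from O9.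
3. Forward: neryl acetate → (Z)-iodoalkenyl enal (C3–C9) → allylboration adds C10, C1, C2 and the isopropyl group → silylation of O9 → diboration of the vinyl group → ring closure C2–C3 with oxidation of C1–B → acylation of O1 → desilylation. The only carbocycle formed is the ten-membered ring.
4. Stereochemistry: 7Z from nerol; 3Z from the Z-selective iodo-Wittig reaction and a stereoretentive coupling; C9 and C10 (syn) from a chiral (Z)-allylborane; C1 from catalyst-controlled syn-diboration, retained through coupling and oxidation.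

Key step: step 9

Assumption: the diol catalyst of step 8 is taken to deliver boron to the Re face of the vinyl carbon that becomes C1; the pseudo-enantiomer (glucal- or rhamnal-derived) that favours this face is the one used.

**Route**

Step 1
Reactants: 1 neryl acetate
Product: 2 (2Z)-5-(3,3-dimethyloxiran-2-yl)-3-methylpent-2-en-1-yl acetate
Conditions: mCPBA, CH2Cl2, 0 °C
Reagents that add atoms: 3-chloroperoxybenzoic acid (mCPBA), OOC(=O)c1cccc(Cl)c1
Why: Prilezhaev epoxidation, selective for the distal trisubstituted alkene because the 2,3-alkene is deactivated by the allylic acetate; the new stereocentre is racemic and is destroyed in step 2.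

Step 2
Reactants: 2 (2Z)-5-(3,3-dimethyloxiran-2-yl)-3-methylpent-2-en-1-yl acetate
Product: 3 (2Z)-3-methyl-6-oxohex-2-en-1-yl acetate
Conditions: H5IO6, THF/H2O, 0 °C
Reagents that add atoms: none
Why: Acid-mediated epoxide hydrolysis and periodate glycol cleavage (Malaprade reaction) in one pot remove the isopropylidene carbon as acetone and leave the aldehyde, the acetate and the 2Z alkene untouched.

Step 3
Reactants: 3 (2Z)-3-methyl-6-oxohex-2-en-1-yl acetate
Product: 4 (2Z,6Z)-7-iodo-3-methylocta-2,6-dien-1-yl acetate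
Conditions: EtPPh3I, n-BuLi, THF, rt; I2, −78 °C; NaN(SiMe3)2, −20 °C; then 3, −78 °C
Reagents that add atoms: ethyltriphenylphosphonium iodide, CC[P+](c1ccccc1)(c1ccccc1)c1ccccc1.[I-]; iodine, II
Why: Stork–Zhao iodo-Wittig olefination, in which the non-stabilised α-iodo ylide adds under kinetic control and the cis-oxaphosphetane collapses to the (Z)-iodoalkene (iodine cis to the chain) at a temperature where the acetate is not attacked.

Step 4
Reactants: 4 (2Z,6Z)-7-iodo-3-methylocta-2,6-dien-1-yl acetate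
Product: 5 (2Z,6Z)-7-iodo-3-methylocta-2,6-dien-1-ol
Conditions: K2CO3, MeOH, 0 °C → rt
Reagents that add atoms: none
Why: Base-catalysed transesterification (methanolysis of the acetate) frees the allylic alcohol without touching the alkenyl iodide.

Step 5
Reactants: 5 (2Z,6Z)-7-iodo-3-methylocta-2,6-dien-1-ol
Product: 6 (2Z,6Z)-7-iodo-3-methylocta-2,6-dienal
Conditions: TEMPO (cat.), PhI(OAc)2, CH2Cl2, rt
Reagents that add atoms: none
Why: TEMPO/PhI(OAc)2 oxidation (oxoammonium mechanism) of the allylic alcohol to the enal under neutral conditions that should not isomerise the 2Z double bond.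

Step 6
Reactants: 6 (2Z,6Z)-7-iodo-3-methylocta-2,6-dienal; 7 (Z)-4-methylpent-2-ene
Product: 11 (3S,4R,5Z,9Z)-10-iodo-6-methyl-3-(propan-2-yl)undeca-1,5,9-trien-4-ol, via allylpotassium 8 (not isolated), via allylborane 9 (not isolated), via borinate 10 (not isolated)
Conditions: 7, n-BuLi, KOt-Bu, THF, −78 → −45 °C; (+)-Ipc2BOMe [(−)-α-pinene series], −78 °C; BF3·OEt2; 6, −78 °C; then NaOH, H2O2, 0 °C → rt
Reagents that add atoms: none
Why: Brown asymmetric allylboration with a (Z)-γ-substituted allylborane, in which the closed chair transition state turns the Z geometry into the syn relation of hydroxyl and isopropyl and the isopinocampheyl groups of the (−)-α-pinene series send the allyl unit to the Re face of the aldehyde, which sets the two centres that become C9 and C10.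

Step 7
Reactants: 11 (3S,4R,5Z,9Z)-10-iodo-6-methyl-3-(propan-2-yl)undeca-1,5,9-trien-4-ol
Product: 12 tert-butyl{[(3S,4R,5Z,9Z)-10-iodo-6-methyl-3-(propan-2-yl)undeca-1,5,9-trien-4-yl]oxy}dimethylsilane
Conditions: TBSOTf, 2,6-lutidine, CH2Cl2, −78 → 0 °C
Reagents that add atoms: tert-butyldimethylsilyl trifluoromethanesulfonate, CC(C)(C)[Si](C)(C)OS(=O)(=O)C(F)(F)F
Why: Silyl ether formation with the silyl triflate on a hindered secondary alcohol, so that O9 can neither direct the diboration nor the coupling and stays distinct from the later O1.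

Step 8
Reactants: 12 tert-butyl{[(3S,4R,5Z,9Z)-10-iodo-6-methyl-3-(propan-2-yl)undeca-1,5,9-trien-4-yl]oxy}dimethylsilane
Product: 14 2,2'-[(2R,3R,4R,5Z,9Z)-4-[(tert-butyldimethylsilyl)oxy]-10-iodo-6-methyl-3-(propan-2-yl)undeca-5,9-diene-1,2-diyl]bis(4,4,5,5-tetramethyl-1,3,2-dioxaborolane), via bis(neopentylglycolato)boronate 13 (not isolated)
Conditions: B2(neo)2, TBS-DHG or dihydrorhamnal (10 mol %, the pseudo-enantiomer that gives the 2R product), DBU (10 mol %), THF, 60 °C; then pinacol, rt
Reagents that add atoms: bis(neopentyl glycolato)diboron, CC1(C)COB(OC1)B1OCC(C)(C)CO1; pinacol, CC(C)(O)C(C)(C)O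
Why: Diol-catalysed, metal-free enantioselective alkene diboration, in which the chiral diboron formed by exchange of the catalyst with B2(neo)2 adds both boron atoms syn to the Re face of the vinyl group and so sets C1 by catalyst control, while the trisubstituted alkenes and the alkenyl iodide (which a zerovalent platinum diboration catalyst would attack) stay untouched and pinacol exchange gives the stable bis(pinacol) ester.

Step 9
Reactants: 14 2,2'-[(2R,3R,4R,5Z,9Z)-4-[(tert-butyldimethylsilyl)oxy]-10-iodo-6-methyl-3-(propan-2-yl)undeca-5,9-diene-1,2-diyl]bis(4,4,5,5-tetramethyl-1,3,2-dioxaborolane)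
Product: 16 (1R,3Z,7Z,9S,10S)-9-[(tert-butyldimethylsilyl)oxy]-3,7-dimethyl-10-(propan-2-yl)cyclodeca-3,7-dien-1-ol, via macrocyclic boronate 15 (not isolated)
Conditions: Pd(OAc)2 (10 mol %), RuPhos (12 mol %), KOH, degassed THF/H2O 10:1, 70 °C, syringe-pump addition of 14 (final 2 mM); then H2O2, 0 °C → rt
Reagents that add atoms: hydrogen peroxide, OO
Why: Zerovalent palladium (from Pd(OAc)2 and RuPhos) inserts into the C3–I bond with retention, hydroxide turns the primary C2–B(pin) into a boronate whose transfer to divalent palladium is accelerated by the neighbouring C1–B(pin), and C(sp3)–C(sp2) reductive elimination from the eleven-membered alkyl(alkenyl)palladium ring forms C2–C3; alkaline H2O2 then replaces boron on C1 by hydroxyl with retention (1,2-shift from boron to oxygen). The closest known reaction types are the Suzuki–Miyaura coupling of vicinal bis(boronates) at the primary carbon with alkenyl halides and the B-alkyl Suzuki–Miyaura macrocyclisation, used here at the lower end of ring size. The ten-membered carbocycle is closed by reductive elimination within a palladacycle (a cross-coupling ring closure with C2 as the nucleophilic and C3 as the electrophilic terminus), helped by the two Z-alkenes and the C9/C10 substituents, which limit the conformations of the chain. No stereocentre is created: C1, C9 and C10 are carried through and the 3Z geometry follows from retention at C3. The step needs primary-over-secondary boron selectivity (sterics and the vicinal-boron effect), ring closure over oligomerisation (slow addition to high dilution) and reductive elimination over β-hydride elimination (bulky biaryl phosphine). A two-electron transmetalation is chosen because a radical at C2 would add 5-exo to C8.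

Step 10
Reactants: 16 (1R,3Z,7Z,9S,10S)-9-[(tert-butyldimethylsilyl)oxy]-3,7-dimethyl-10-(propan-2-yl)cyclodeca-3,7-dien-1-ol; 17 4-[(tert-butyldimethylsilyl)oxy]benzoic acid
Product: 18 (1R,3Z,7Z,9S,10S)-9-[(tert-butyldimethylsilyl)oxy]-3,7-dimethyl-10-(propan-2-yl)cyclodeca-3,7-dien-1-yl 4-[(tert-butyldimethylsilyl)oxy]benzoate
Conditions: DCC, DMAP, CH2Cl2, rt
Reagents that add atoms: none
Why: Steglich esterification (carbodiimide activation, acyl transfer by DMAP) of the only free hydroxyl, so that the acyl group can go only to O1.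

Step 11
Reactants: 18 (1R,3Z,7Z,9S,10S)-9-[(tert-butyldimethylsilyl)oxy]-3,7-dimethyl-10-(propan-2-yl)cyclodeca-3,7-dien-1-yl 4-[(tert-butyldimethylsilyl)oxy]benzoate
Product: 19 (1R,3Z,7Z,9S,10R)-9-hydroxy-3,7-dimethyl-10-(propan-2-yl)cyclodeca-3,7-dien-1-yl 4-hydroxybenzoate
Conditions: TBAF, AcOH, THF, 0 °C → rt
Reagents that add atoms: none
Why: Fluoride-mediated cleavage of the aryl and the alkyl silyl ether in one operation, buffered with acetic acid so that no alkoxide is present to cause 1,3-acyl migration from O1 to O9 or ester cleavage.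

**Compound list**

1 | neryl acetate, (2Z)-3,7-dimethylocta-2,6-dien-1-yl acetate | CC(=O)OC/C=C(C)\CCC=C(C)C | starting material
2 | (2Z)-5-(3,3-dimethyloxiran-2-yl)-3-methylpent-2-en-1-yl acetate (racemic at the oxirane carbon) | CC(=O)OC/C=C(C)\CCC1OC1(C)C | intermediate
3 | (2Z)-3-methyl-6-oxohex-2-en-1-yl acetate | CC(=O)OC/C=C(C)\CCC=O | intermediate
4 | (2Z,6Z)-7-iodo-3-methylocta-2,6-dien-1-yl acetate | CC(=O)OC/C=C(C)\CC/C=C(C)\I | intermediate
5 | (2Z,6Z)-7-iodo-3-methylocta-2,6-dien-1-ol | OC/C=C(C)\CC/C=C(C)\I | intermediate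
6 | (2Z,6Z)-7-iodo-3-methylocta-2,6-dienal | O=C/C=C(C)\CC/C=C(C)\I | intermediate
7 | (Z)-4-methylpent-2-ene | C/C=C\C(C)C | starting material
8 | [(2Z)-4-methylpent-2-en-1-yl]potassium (not isolated) | [K+].[CH2-]/C=C\C(C)C | intermediate
9 | [(2Z)-4-methylpent-2-en-1-yl]bis[(+)-isopinocampheyl]borane, Ipc groups of the (−)-α-pinene series (not isolated) | CC(C)/C=C\CB([C@H]1C[C@H]2C[C@@H]([C@@H]1C)C2(C)C)[C@H]1C[C@H]2C[C@@H]([C@@H]1C)C2(C)C | intermediate
10 | bis[(+)-isopinocampheyl]borinate of alcohol 11 (not isolated) | I/C(C)=C\CC/C(C)=C\[C@H](OB([C@H]1C[C@H]2C[C@@H]([C@@H]1C)C2(C)C)[C@H]1C[C@H]2C[C@@H]([C@@H]1C)C2(C)C)[C@@H](C(C)C)C=C | intermediate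
11 | (3S,4R,5Z,9Z)-10-iodo-6-methyl-3-(propan-2-yl)undeca-1,5,9-trien-4-ol | I/C(C)=C\CC/C(C)=C\[C@H](O)[C@@H](C(C)C)C=C | intermediate
12 | tert-butyl{[(3S,4R,5Z,9Z)-10-iodo-6-methyl-3-(propan-2-yl)undeca-1,5,9-trien-4-yl]oxy}dimethylsilane | I/C(C)=C\CC/C(C)=C\[C@H](O[Si](C)(C)C(C)(C)C)[C@@H](C(C)C)C=C | intermediate
13 | 2,2'-[(2R,3R,4R,5Z,9Z)-4-[(tert-butyldimethylsilyl)oxy]-10-iodo-6-methyl-3-(propan-2-yl)undeca-5,9-diene-1,2-diyl]bis(5,5-dimethyl-1,3,2-dioxaborinane) (not isolated) | I/C(C)=C\CC/C(C)=C\[C@H](O[Si](C)(C)C(C)(C)C)[C@@H](C(C)C)[C@H](B1OCC(C)(C)CO1)CB1OCC(C)(C)CO1 | intermediate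
14 | 2,2'-[(2R,3R,4R,5Z,9Z)-4-[(tert-butyldimethylsilyl)oxy]-10-iodo-6-methyl-3-(propan-2-yl)undeca-5,9-diene-1,2-diyl]bis(4,4,5,5-tetramethyl-1,3,2-dioxaborolane) | I/C(C)=C\CC/C(C)=C\[C@H](O[Si](C)(C)C(C)(C)C)[C@@H](C(C)C)[C@H](B1OC(C)(C)C(C)(C)O1)CB1OC(C)(C)C(C)(C)O1 | intermediate
15 | 2-[(1R,3Z,7Z,9R,10R)-9-[(tert-butyldimethylsilyl)oxy]-3,7-dimethyl-10-(propan-2-yl)cyclodeca-3,7-dien-1-yl]-4,4,5,5-tetramethyl-1,3,2-dioxaborolane (not isolated) | C/C1=C/[C@H](O[Si](C)(C)C(C)(C)C)[C@@H](C(C)C)[C@H](B2OC(C)(C)C(C)(C)O2)C/C(C)=C\CC1 | intermediate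
16 | (1R,3Z,7Z,9S,10S)-9-[(tert-butyldimethylsilyl)oxy]-3,7-dimethyl-10-(propan-2-yl)cyclodeca-3,7-dien-1-ol | C/C1=C/[C@H](O[Si](C)(C)C(C)(C)C)[C@@H](C(C)C)[C@H](O)C/C(C)=C\CC1 | intermediate
17 | 4-[(tert-butyldimethylsilyl)oxy]benzoic acid | CC(C)(C)[Si](C)(C)Oc1ccc(cc1)C(O)=O | starting material
18 | (1R,3Z,7Z,9S,10S)-9-[(tert-butyldimethylsilyl)oxy]-3,7-dimethyl-10-(propan-2-yl)cyclodeca-3,7-dien-1-yl 4-[(tert-butyldimethylsilyl)oxy]benzoate | C/C1=C/[C@H](O[Si](C)(C)C(C)(C)C)[C@@H](C(C)C)[C@H](OC(=O)c2ccc(O[Si](C)(C)C(C)(C)C)cc2)C/C(C)=C\CC1 | intermediate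
19 | (1R,3Z,7Z,9S,10R)-9-hydroxy-3,7-dimethyl-10-(propan-2-yl)cyclodeca-3,7-dien-1-yl 4-hydroxybenzoate | C/C1=C/[C@H](O)[C@@H](C(C)C)[C@H](OC(=O)c2ccc(O)cc2)C/C(C)=C\CC1 | target

**Summary**

Total step count: 11. Longest linear sequence: 11 steps (1 → 19).

**Steps most likely to fail**

Step 9 (ring closure). Intermolecular coupling and protodeboronation of the primary boronate may outrun closure of the ten-membered ring, and β-hydride elimination from the alkylpalladium intermediate may compete. The fallback closes the same bond through a ketone enolate instead of a boronate and sets out from 12. Tsuji–Wacker oxidation of the vinyl group (PdCl2, CuCl, O2, DMF/H2O) should give the methyl ketone (3R,4S,5Z,9Z)-4-[(tert-butyldimethylsilyl)oxy]-10-iodo-6-methyl-3-(propan-2-yl)undeca-5,9-dien-2-one F1. Its kinetic methyl-side enolate (KN(SiMe3)2, THF, −78 °C) would be coupled with the alkenyl iodide in a palladium-catalysed intramolecular ketone α-alkenylation (Pd2(dba)3, Xantphos, THF, 60 °C, high dilution) to the cyclodecadienone (3Z,7Z,9S,10R)-9-[(tert-butyldimethylsilyl)oxy]-3,7-dimethyl-10-(propan-2-yl)cyclodeca-3,7-dien-1-one F2. Corey–Bakshi–Shibata reduction ((S)-2-methyl-CBS-oxazaborolidine, catecholborane, −78 °C, with C10 as the large group) should then give 16, where the route is rejoined.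

Step 8 (diboration). Facial discrimination in the boron addition to the hindered vinyl group next to the C10 stereocentre may be insufficient, so that C1 forms as a mixture. The fallback sets the centre by ketone reduction instead and sets out from 12. The diboration is run without relying on its selectivity (if need be with B2pin2, Cs2CO3, MeOH, THF, 70 °C), and 14 together with its C2 epimer, the (2S,3R,4R) bis(boronate) F3, is taken through the conditions of step 9. This should give 16 together with its C1 epimer, the (1S,9S,10S) alcohol F4. Oxidation of the mixture (Dess–Martin periodinane, NaHCO3, CH2Cl2) converges both on the ketone F2 of the first fallback, and the same CBS reduction returns the route to 16.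

Step 6 (allylboration). Loss of the Z geometry of the isopropyl-substituted allylpotassium, or weak enantioface control with the β,β-disubstituted enal, would erode the syn and absolute selectivity. The fallback uses auxiliary control and sets out from 6. An Evans syn-aldol reaction with (4R)-4-benzyl-3-(3-methylbutanoyl)-1,3-oxazolidin-2-one (Bu2BOTf, i-Pr2NEt, CH2Cl2, −78 → 0 °C) should give the aldol (4R)-4-benzyl-3-[(2R,3S,4Z,8Z)-3-hydroxy-9-iodo-5-methyl-2-(propan-2-yl)deca-4,8-dienoyl]-1,3-oxazolidin-2-one F5. Silylation (TBSOTf, 2,6-lutidine) would give its silyl ether F6. Reductive removal of the auxiliary (LiBH4, MeOH, THF, 0 °C) would give (2S,3S,4Z,8Z)-3-[(tert-butyldimethylsilyl)oxy]-9-iodo-5-methyl-2-(propan-2-yl)deca-4,8-dien-1-ol F7. Oxidation (Dess–Martin periodinane) would give the aldehyde (2R,3S,4Z,8Z)-3-[(tert-butyldimethylsilyl)oxy]-9-iodo-5-methyl-2-(propan-2-yl)deca-4,8-dienal F8, and Wittig methylenation (MePPh3Br, KOt-Bu, THF, −78 → 0 °C) returns the route to 12.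

**Further compounds**

F1 | step 9 | (3R,4S,5Z,9Z)-4-[(tert-butyldimethylsilyl)oxy]-10-iodo-6-methyl-3-(propan-2-yl)undeca-5,9-dien-2-one | I/C(C)=C\CC/C(C)=C\[C@H](O[Si](C)(C)C(C)(C)C)[C@@H](C(C)C)C(C)=O
F2 | step 9 | (3Z,7Z,9S,10R)-9-[(tert-butyldimethylsilyl)oxy]-3,7-dimethyl-10-(propan-2-yl)cyclodeca-3,7-dien-1-one | C/C1=C/[C@H](O[Si](C)(C)C(C)(C)C)[C@@H](C(C)C)C(=O)C/C(C)=C\CC1
F3 | step 8 | 2,2'-[(2S,3R,4R,5Z,9Z)-4-[(tert-butyldimethylsilyl)oxy]-10-iodo-6-methyl-3-(propan-2-yl)undeca-5,9-diene-1,2-diyl]bis(4,4,5,5-tetramethyl-1,3,2-dioxaborolane) | I/C(C)=C\CC/C(C)=C\[C@H](O[Si](C)(C)C(C)(C)C)[C@@H](C(C)C)[C@@H](B1OC(C)(C)C(C)(C)O1)CB1OC(C)(C)C(C)(C)O1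
F4 | step 8 | (1S,3Z,7Z,9S,10S)-9-[(tert-butyldimethylsilyl)oxy]-3,7-dimethyl-10-(propan-2-yl)cyclodeca-3,7-dien-1-ol | C/C1=C/[C@H](O[Si](C)(C)C(C)(C)C)[C@@H](C(C)C)[C@@H](O)C/C(C)=C\CC1
F5 | step 6 | (4R)-4-benzyl-3-[(2R,3S,4Z,8Z)-3-hydroxy-9-iodo-5-methyl-2-(propan-2-yl)deca-4,8-dienoyl]-1,3-oxazolidin-2-one | I/C(C)=C\CC/C(C)=C\[C@H](O)[C@@H](C(C)C)C(=O)N1[C@H](Cc2ccccc2)COC1=O
F6 | step 6 | (4R)-4-benzyl-3-[(2R,3S,4Z,8Z)-3-[(tert-butyldimethylsilyl)oxy]-9-iodo-5-methyl-2-(propan-2-yl)deca-4,8-dienoyl]-1,3-oxazolidin-2-one | I/C(C)=C\CC/C(C)=C\[C@H](O[Si](C)(C)C(C)(C)C)[C@@H](C(C)C)C(=O)N1[C@H](Cc2ccccc2)COC1=O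
F7 | step 6 | (2S,3S,4Z,8Z)-3-[(tert-butyldimethylsilyl)oxy]-9-iodo-5-methyl-2-(propan-2-yl)deca-4,8-dien-1-ol | I/C(C)=C\CC/C(C)=C\[C@H](O[Si](C)(C)C(C)(C)C)[C@@H](C(C)C)CO
F8 | step 6 | (2R,3S,4Z,8Z)-3-[(tert-butyldimethylsilyl)oxy]-9-iodo-5-methyl-2-(propan-2-yl)deca-4,8-dienal | I/C(C)=C\CC/C(C)=C\[C@H](O[Si](C)(C)C(C)(C)C)[C@@H](C(C)C)C=O
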